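## Analysis of the target

The target 9 is 5-nonadecyl-1H-pyrrole-2-carbaldehyde: one aromatic five-membered ring (N1, C2, C3, C4, C5) with a formyl group on C2, an unbranched saturated C19 chain on C5, a free N–H, and unsubstituted C3 and C4. It has no stereocentre and no double-bond geometry, so the problem is one of connectivity and regiochemistry only. The two different substituents must flank the nitrogen and nothing may end up on C3 or C4.

The feature on which this plan rests is the atom set N1, C2, C3, C4, C5 plus the exocyclic formyl carbon and its oxygen. This C5NO unit is an isomer of a pyridine N-oxide in which one carbon next to nitrogen has left the ring and taken the oxygen with it. The chain sits on the other carbon next to nitrogen.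

The sensitive groups are the electron-rich pyrrole, which is prone to acid-catalysed oligomerisation and autoxidation (most of all at the stage of a 2-alkylpyrrole without the formyl group), the aldehyde, and the acidic N–H. The C19 chain makes every intermediate waxy and poorly soluble in polar media, and chain-bearing by-products are hard to separate. Odd-numbered C19 building blocks are not commodity chemicals, so the chain is best assembled as C18 + C1. With so little structural complexity, the difficulty lies in reaching a 2,5-disubstituted N–H pyrrole in very few steps without unstable alkylpyrroles and without regioisomers.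

## Retrosynthetic reasoning

**9 to 5.** The N1–C2 bond of the pyrrole 9 is cut, N1 is reconnected to the formyl carbon, and the oxygen is returned from carbon to nitrogen. This ring expansion leads back to 2-nonadecylpyridine 1-oxide 5. The cut is made here because it is the only disconnection that makes the pyrrole ring and the formyl group from one ring. A 2-monosubstituted pyridine already holds the chain next to nitrogen, so the 2,5-relationship of 9 is fixed by the structure of 5. The forward reaction is a photochemical ring contraction with a divalent copper salt as additive. It has to move oxygen from N1 to the unsubstituted C6 (oxaziridine 6), open to the 1,2-oxazepine 7, and re-close through the 2H-pyrrole 8 to 9. The precursor 5 is an isomer of 9 and a far simpler compound, an N-oxide of a monoalkylpyridine.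

**5 to 4.** The N–O bond of 5 is cut, which leads to 2-nonadecylpyridine 4. The forward reaction is a peracid N-oxidation, which a saturated chain and a pyridine ring tolerate. The oxygen is put on after the chain because lateral metalation of the free pyridine is cleaner than that of its N-oxide.

**4 to 1 and 2.** The bond between the first and second chain carbon of 4 is cut. This gives 2-methylpyridine 1, whose methyl group becomes the first chain carbon, and 1-bromooctadecane 2, the cheapest long-chain electrophile. The odd C19 chain thus arises as C1 + C18. The forward reaction is lateral lithiation of 1 to the aza-allyl anion 3 and SN2 alkylation with 2.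

## Alternatives that were turned down

**Alternative 1:** the textbook route cuts the C2–CHO bond and then the ring–chain bond. 1H-Pyrrole A1 is acylated with nonadecanoyl chloride A2 to 1-(1H-pyrrol-2-yl)nonadecan-1-one A3, A3 is reduced to 2-nonadecyl-1H-pyrrole A4, and a Vilsmeier–Haack formylation of A4 at the free alpha position gives 9. Turned down for these reasons:
- It builds nothing of the skeleton: three electrophilic or reductive operations on a bought ring, each setting one group.
- A2 comes from an odd-chain C19 acid that is not a commodity.
- A4 is an electron-rich alkylpyrrole that oxidises in air and oligomerises with acid, and it must be purified as a wax.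
- The acylation of A1 has to be steered away from N-acylation and 2,5-diacylation.
- The step count is no lower than that of the chosen route.

**Alternative 2:** a Paal–Knorr ring synthesis cuts both C–N bonds. A Stetter union of icosanal A5 with 1,1-dimethoxybut-3-en-2-one A6 would give 1,1-dimethoxytetracosane-2,5-dione A7. Condensation of A7 with an ammonia source would give 2-(dimethoxymethyl)-5-nonadecyl-1H-pyrrole A8, and acetal hydrolysis would give 9. Turned down because the key step only dehydrates a precursor that already holds every carbon and every oxidation level of the product, so the difficulty moves into the synthesis of A7. A7 is an alpha-keto acetal and a 1,4-diketone at once and is prone to intramolecular aldol condensation. A5 and A6 are neither cheap nor stable, and acid hydrolysis of A8 exposes an electron-rich pyrrole to the conditions it tolerates least. The route needs at least three steps from less accessible materials.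

**Alternative 3:** a radical C–H alkylation cuts the C5–chain bond in one step. Decarboxylation of icosanoic acid A10 (AgNO3/(NH4)2S2O8 or anodic oxidation) would give a primary alkyl radical that adds to C5 of 1H-pyrrole-2-carbaldehyde A9 to give 9 after rearomatisation. Turned down on mechanistic grounds:
- The primary alkyl radical is nucleophilic, and A9 is still a pi-excessive heterocycle that cannot be protonated into an electron-poor acceptor as an azine can, so the polarities are mismatched.
- Addition at C3 and C4 and hydrogen abstraction from the formyl C–H would compete.
- The oxidant needed for the decarboxylation also oxidises the pyrrole, and radical dimerisation consumes A10.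
- The regioisomers would all carry the same C19 chain and would be very hard to separate.

Key step: step 3

Remark on the chemistry: the target is achiral, so no configuration has to be assigned. CuSO4 in step 3 is taken as an additive that is recovered unchanged.

## Route

Step 1
Reactants: 1 2-methylpyridine; 2 1-bromooctadecane
Product: 4 2-nonadecylpyridine, via 2-picolyllithium 3 (not isolated)
Conditions: 1 (1.3 equiv), n-BuLi (1.25 equiv), THF, −78 → −20 °C; then 2 (1.0 equiv) in THF, −78 °C → rt; aq. NH4Cl
Reagents that add atoms: n-butyllithium, [Li]CCCC (its lithium stays in 3 only; no atom of it remains in 4)
Why: Lateral lithiation of the 2-methyl group of 1 gives the resonance-stabilised aza-allyl anion 3, which is alkylated by the unhindered primary bromide 2 in an SN2 reaction. The excess of 3 over 2 and the lower acidity of the CH2 group of 4 should limit a second alkylation, and surplus 1 is removed by evaporation.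

Step 2
Reactants: 4 2-nonadecylpyridine
Product: 5 2-nonadecylpyridine 1-oxide
Conditions: mCPBA (1.2 equiv), CH2Cl2, 0 °C → rt; aq. K2CO3 wash
Reagents that add atoms: mCPBA (3-chloroperoxybenzoic acid), OOC(=O)c1cccc(Cl)c1
Why: Electrophilic N-oxidation of the pyridine lone pair by a peracid; the saturated chain and the ring carbons are inert under these conditions.

Step 3
Reactants: 5 2-nonadecylpyridine 1-oxide
Product: 9 5-nonadecyl-1H-pyrrole-2-carbaldehyde, via bicyclic oxaziridine 6 (not isolated), via 3-nonadecyl-1,2-oxazepine 7 (not isolated), via 2-formyl-2H-pyrrole 8 (not isolated)
Conditions: hν (254 nm, low-pressure Hg lamp, quartz), CuSO4·5H2O (2 equiv), degassed MeOH (ca. 5 mM), 15–20 °C, argon; stopped at partial conversion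
Reagents that add atoms: none
Why: Excitation of the N-oxide chromophore of 5 (pyridine numbering: N1, chain-bearing C2, unsubstituted C6) moves oxygen onto C6 and closes the three-membered oxaziridine ring of 6 by a photochemical four-electron electrocyclisation of the C6=N1–O unit. A thermal six-electron disrotatory ring opening of the arene oxide–oxepine type then breaks the N1–C6 bond and gives the seven-membered 1,2-oxazepine 7. Cleavage of the weak N–O bond of 7 and bonding of nitrogen to the former C5, in effect a 1,3-shift of nitrogen across the O–C6=C5 enol ether unit, closes the five-membered ring of 8 in a 5-exo mode and turns C6 into the formyl carbon; a 1,5-hydrogen shift from the sp3 carbon of 8 to nitrogen then gives the aromatic pyrrole 9. The closest known reaction type is the photochemical ring contraction of pyridine N-oxides, 2-alkyl members included, to 2-formylpyrroles in the presence of divalent copper salts. The copper ion is expected to bind nitrogen at the ring-opened stage and to favour the recyclisation over polymerisation, over deoxygenation and over the competing path to 3-hydroxypyridines. The selectivity needed is regiochemical: oxygen must migrate to C6 and not to C2, which would end in a 2-acylpyrrole, and the chain on C2, which would make the oxaziridine carbon fully substituted, secures the C6 mode. The stereocentres of 6 and 8 are transient, racemic and erased on aromatisation, so no stereocontrol is needed. Irradiation is stopped at partial conversion because 9 also absorbs at this wavelength, and recovered 5 is recycled.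

## Compound list

1 | 2-methylpyridine | Cc1ccccn1 | starting material
2 | 1-bromooctadecane | CCCCCCCCCCCCCCCCCCBr | starting material
3 | (pyridin-2-ylmethyl)lithium | [Li]Cc1ccccn1 | intermediate (not isolated)
4 | 2-nonadecylpyridine | CCCCCCCCCCCCCCCCCCCc1ccccn1 | intermediate
5 | 2-nonadecylpyridine 1-oxide | CCCCCCCCCCCCCCCCCCCc1cccc[n+]1[O-] | intermediate
6 | 2-nonadecyl-7-oxa-1-azabicyclo[4.1.0]hepta-2,4-diene (racemic) | CCCCCCCCCCCCCCCCCCCC1=CC=CC2ON12 | intermediate (not isolated)
7 | 3-nonadecyl-1,2-oxazepine | CCCCCCCCCCCCCCCCCCCC1=NOC=CC=C1 | intermediate (not isolated)
8 | 5-nonadecyl-2H-pyrrole-2-carbaldehyde (racemic) | CCCCCCCCCCCCCCCCCCCC1=NC(C=O)C=C1 | intermediate (not isolated)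
9 | 5-nonadecyl-1H-pyrrole-2-carbaldehyde | CCCCCCCCCCCCCCCCCCCc1ccc(C=O)[nH]1 | target

## Step count and risk

Total step count: 3. Longest linear sequence: 3 steps (1 → 4 → 5 → 9, with 2 entering in step 1).

**Step 3 (key step).** Four things are most likely to go wrong:
- Oxygen migrates to the chain-bearing carbon, which ends in an acylpyrrole isomer. The two alpha positions differ only by the alkyl group.
- The substrate is photodeoxygenated back to 4 through the triplet manifold. This costs throughput only, since 4 re-enters at step 2.
- The ring-opened stage is diverted to polymer or solvent adducts. Copper coordination may be less effective in methanol with an aggregating amphiphile than in the aqueous medium of the parent reaction.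
- The product is destroyed by secondary photolysis on over-irradiation.

The fallback abandons the ring contraction and builds both substituents on a preformed pyrrole. It sets out from 2. Magnesium in THF gives octadecylmagnesium bromide F1. F1 (2.2 equiv, the first equivalent being consumed by the N–H) adds to commercial 1H-pyrrole-2-carbaldehyde at 0 °C and gives, after aqueous NH4Cl, racemic 1-(1H-pyrrol-2-yl)nonadecan-1-ol F2, which is used crude. NaBH4 in refluxing 2-propanol removes the hydroxyl group of F2 by elimination and hydride addition and gives 2-nonadecyl-1H-pyrrole F3. A Vilsmeier–Haack formylation of F3 (POCl3, DMF, 0 °C, then aqueous NaOAc) attacks the only free alpha position and comes back to the route at 9. This costs four steps and passes through the air-sensitive F3, which is why it is the fallback and not the plan.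

**Step 1.** The basic carbanion 3 may eliminate HBr from 2 instead of substituting it. Proton transfer from 4 to 3 may lead to a second alkylation. The waxy bromide may precipitate at low temperature and react incompletely.

The fallback makes the same chain by olefination instead of alkylation and sets out from 2. Heating 2 with PPh3 gives octadecyl(triphenyl)phosphonium bromide F4. NaN(SiMe3)2 in THF converts F4 into octadecylidene(triphenyl)phosphorane F5. A Wittig reaction of F5 with commercial pyridine-2-carbaldehyde gives 2-[(1Z)-nonadec-1-en-1-yl]pyridine F6, mainly as the Z isomer, whose geometry is of no consequence. Hydrogenation of F6 (H2, Pd/C, EtOAc, rt) saturates the alkene without touching the pyridine ring and comes back to the route at 4.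

**Step 2.** The oxidation itself is reliable. The likely loss is in the work-up, where the amphiphilic N-oxide forms emulsions and a salt with the acid by-product, so that extraction is incomplete.

The fallback reverses the order of C–C and N–O bond formation and sets out from 2. Commercial 2-methylpyridine 1-oxide is deprotonated at the methyl group with LiN(i-Pr)2 in THF at −78 °C to give (1-oxidopyridin-1-ium-2-yl)methyllithium F7. Alkylation of F7 with 2 comes back to the route at 5 and saves one step. It is not the plan because metalation of the N-oxide can also take place at the ring position next to nitrogen, and the lithiated N-oxide is less stable than 3.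

## Further compounds

F1 | step 3 | octadecylmagnesium bromide | CCCCCCCCCCCCCCCCCC[Mg]Br
F2 | step 3 | 1-(1H-pyrrol-2-yl)nonadecan-1-ol (racemic) | CCCCCCCCCCCCCCCCCCC(O)c1ccc[nH]1
F3 | step 3 | 2-nonadecyl-1H-pyrrole | CCCCCCCCCCCCCCCCCCCc1ccc[nH]1
F4 | step 1 | octadecyl(triphenyl)phosphonium bromide | CCCCCCCCCCCCCCCCCC[P+](c1ccccc1)(c1ccccc1)c1ccccc1.[Br-]
F5 | step 1 | octadecylidene(triphenyl)phosphorane | CCCCCCCCCCCCCCCCCC=P(c1ccccc1)(c1ccccc1)c1ccccc1
F6 | step 1 | 2-[(1Z)-nonadec-1-en-1-yl]pyridine | CCCCCCCCCCCCCCCCC/C=C\c1ccccn1
F7 | step 2 | (1-oxidopyridin-1-ium-2-yl)methyllithium | [Li]Cc1cccc[n+]1[O-]
A1 | alternative 1 | 1H-pyrrole | c1cc[nH]c1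
A2 | alternative 1 | nonadecanoyl chloride | CCCCCCCCCCCCCCCCCCC(=O)Cl
A3 | alternative 1 | 1-(1H-pyrrol-2-yl)nonadecan-1-one | CCCCCCCCCCCCCCCCCCC(=O)c1ccc[nH]1
A4 | alternative 1 | 2-nonadecyl-1H-pyrrole | CCCCCCCCCCCCCCCCCCCc1ccc[nH]1
A5 | alternative 2 | icosanal | CCCCCCCCCCCCCCCCCCCC=O
A6 | alternative 2 | 1,1-dimethoxybut-3-en-2-one | C=CC(=O)C(OC)OC
A7 | alternative 2 | 1,1-dimethoxytetracosane-2,5-dione | CCCCCCCCCCCCCCCCCCCC(=O)CCC(=O)C(OC)OC
A8 | alternative 2 | 2-(dimethoxymethyl)-5-nonadecyl-1H-pyrrole | CCCCCCCCCCCCCCCCCCCc1ccc(C(OC)OC)[nH]1
A9 | alternative 3 | 1H-pyrrole-2-carbaldehyde | O=Cc1ccc[nH]1
A10 | alternative 3 | icosanoic acid | CCCCCCCCCCCCCCCCCCCC(=O)O
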